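**Retrosynthetic overview**
- Target 8 ← acid 6: both pyrrole-ring bromines come last, C3–Br by ipso-bromodecarboxylation and C2–Br by electrophilic bromination in the same flask; 6 ← ester 5 by saponification.
- 5 ← enamino ester 3 by disconnecting C3–C3a (anodic, iodide-mediated dehydrogenative closure of the pyrrole ring); 3 ← 2,5-dibromoaniline 1 + ethyl propiolate 2 (N1–C2 bond by conjugate addition).
- Feature the route rests on: the benzene ring of 8 carries bromine at C4 and C7, para to each other. This maps onto 1 (N on C1, Br on C2 and C5), whose only free ortho carbon is C6. Closing C3–C3a onto C6 puts the bromines at C7 and C4 with no regiochemical choice, and the C3 ester that stabilises the radical is later exchanged for the C3 bromine.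
- Ring order: the benzene ring is bought with 1; the pyrrole ring is the only ring made (step 2).

Key step: step 2

Remark: 3 is drawn as its hydrogen-bonded Z isomer. Any E isomer formed alongside need not be removed, since both isomers interconvert through the imine tautomer and lead to the same radical in step 2.

**Step 1**
Reactants: 1 2,5-dibromoaniline; 2 ethyl propiolate
Product: 3 ethyl (Z)-3-[(2,5-dibromophenyl)amino]prop-2-enoate
Conditions: 2 (1.5 equiv), EtOH, 75 °C (sealed tube), 48 h
Reagents that add atoms: none
Why: Aza-Michael (conjugate) addition of the aniline nitrogen to the ynoate should give the vinylogous carbamate, the Z geometry being favoured by the intramolecular N–H···O=C hydrogen bond, while heating offsets the low nucleophilicity of the dibromoaniline.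

**Step 2**
Reactants: 3 ethyl (Z)-3-[(2,5-dibromophenyl)amino]prop-2-enoate
Product: 5 ethyl 4,7-dibromo-1H-indole-3-carboxylate, via ethyl 4,7-dibromo-3H-indole-3-carboxylate 4 (not isolated)
Conditions: undivided cell, graphite anode, Pt cathode, KI (0.5 equiv), nBu4NBF4 (0.1 M), DMF–EtOH 9:1, constant current (about 5 mA cm⁻²), 2.5 F mol⁻¹, 60 °C, 0.03 M in 3
Reagents that add atoms: none
Why: Iodide is oxidised at the anode to iodine, which iodinates the enamine at nitrogen or at the ester-bearing carbon; homolysis of that weak bond gives a 1-azaallyl radical with spin at the carbon alpha to the ester, stabilised by both the ester and the C=N bond. This radical attacks C6 of the aryl ring in an intramolecular homolytic aromatic substitution that closes the five-membered pyrrole ring (formally 5-exo-trig on the C6=C5 bond), and a second one-electron oxidation with loss of the ring proton gives the 3H-indole 4, which tautomerises to the aromatic 1H-indole 5 while protons are reduced to hydrogen at the cathode. The closest known reaction type is the iodide-mediated electro-oxidative dehydrogenative annulation of N-aryl enamino esters to indole-3-carboxylates in an undivided cell. No stereocentre remains, since C3 of 4 is planarised by the tautomerisation. The step needs attack at an ortho C–H and not at the bromine-bearing ortho carbon: in 3 the ring position C2 carries bromine, so C6 is the only ortho C–H and only the 4,7-dibromo isomer can arise. Chemoselectivity rests on the low potential at which iodide is oxidised, which should spare the product indole, on cathodic proton reduction at Pt lying far positive of aryl bromide cleavage, and on dilution, which disfavours intermolecular enamine coupling.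

**Step 3**
Reactants: 5 ethyl 4,7-dibromo-1H-indole-3-carboxylate
Product: 6 4,7-dibromo-1H-indole-3-carboxylic acid
Conditions: KOH (5 equiv), EtOH–H2O 3:1, 80 °C; then 1 M HCl, 0 °C, to pH 3
Reagents that add atoms: potassium hydroxide, [K+].[OH-]
Why: Acyl-oxygen saponification of the vinylogous carbamate ester should proceed with excess hydroxide and heat, the unactivated aryl bromides being inert to hydroxide and the cold, mild acidification avoiding protodecarboxylation of the indole-3-carboxylic acid.

**Step 4**
Reactants: 6 4,7-dibromo-1H-indole-3-carboxylic acid
Product: 8 2,3,4,7-tetrabromo-1H-indole, via 3,4,7-tribromo-1H-indole 7 (not isolated)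
Conditions: NBS (2.2 equiv), LiOAc (0.2 equiv), dry DMF, 0 °C to rt, dark
Reagents that add atoms: N-bromosuccinimide, O=C1CCC(=O)N1Br
Why: Halodecarboxylation of an electron-rich heteroaromatic acid by electrophilic ipso-substitution (bromonium attack at C3, loss of CO2 from the 3-bromo-3H-indolium carboxylate) should give 7, whose remaining pyrrole C2–H is then brominated by the second equivalent of NBS, the benzene positions C5 and C6 being deactivated by the two flanking bromines.

**Compound list**
1 | 2,5-dibromoaniline | Nc1cc(Br)ccc1Br | starting material
2 | ethyl propiolate | C#CC(=O)OCC | starting material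
3 | ethyl (Z)-3-[(2,5-dibromophenyl)amino]prop-2-enoate | CCOC(=O)/C=C\Nc1cc(Br)ccc1Br | intermediate
4 | ethyl 4,7-dibromo-3H-indole-3-carboxylate (racemic, transient) | CCOC(=O)C1C=Nc2c(Br)ccc(Br)c12 | intermediate (not isolated)
5 | ethyl 4,7-dibromo-1H-indole-3-carboxylate | CCOC(=O)c1c[nH]c2c(Br)ccc(Br)c12 | intermediate
6 | 4,7-dibromo-1H-indole-3-carboxylic acid | OC(=O)c1c[nH]c2c(Br)ccc(Br)c12 | intermediate
7 | 3,4,7-tribromo-1H-indole | Brc1c[nH]c2c(Br)ccc(Br)c12 | intermediate (not isolated)
8 | 2,3,4,7-tetrabromo-1H-indole | Brc1[nH]c2c(Br)ccc(Br)c2c1Br | target

**Total step count:** 4
**Longest linear sequence:** 4 steps (1 → 3 → 5 → 6 → 8)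

**Steps most likely to fail**

1. Step 2. Ring closure onto C6 may be slowed by the two deactivating bromines and by the peri crowding that builds up between the C5 bromine and the ester. Intermolecular coupling of the iodinated or radical enamine, iodination without cyclisation, or cleavage of the enamine could then outrun the cyclisation. The fallback sets out from 1 and builds the pyrrole ring by a sigmatropic route. Oxidation of the amino group with NaBO3·4H2O in AcOH at 55 °C should give 1,4-dibromo-2-nitrobenzene F1. A Bartoli indole synthesis with CH2=CHMgBr (3.2 equiv, THF, −45 °C, NH4Cl work-up), in which the ortho bromine steers the [3,3] shift to the free ortho carbon, should give 4,7-dibromo-1H-indole F2. One equivalent of NBS in DMF at 0 °C should brominate C3 of F2 and so reach 7, where the route is rejoined; the second equivalent of NBS then completes step 4 to 8.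

2. Step 4. The brominated 3H-indolium intermediates may be captured by adventitious water (over-oxidation to oxindole-type products), or the second bromination may stall on the electron-poor, crowded tribromoindole. The fallback sets out from 6 and installs the C2 bromine by deprotonation in place of electrophilic substitution. One equivalent of NBS (DMF, 0 °C) takes 6 only as far as 7, which is isolated this time. Boc2O with catalytic DMAP in MeCN should give tert-butyl 3,4,7-tribromo-1H-indole-1-carboxylate F3. Deprotonation of C2–H with LiN(iPr)2 in THF at −78 °C and quenching with BrCCl2CCl2Br should give tert-butyl 2,3,4,7-tetrabromo-1H-indole-1-carboxylate F4. Mild methanolysis of the crowded carbamate (K2CO3, MeOH, rt) returns to the route at 8.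

3. Step 1. Conjugate addition by the weakly nucleophilic, ortho-hindered aniline may remain incomplete, and the product enamine may add to a second molecule of the ynoate. The fallback sets out from 1 and replaces the addition by a condensation. Heating 1 with ethyl 3,3-diethoxypropanoate and catalytic p-TsOH in toluene, with removal of ethanol, should give 3 directly, where the route is rejoined. This fallback makes no new compound (F0).

**Further compounds**
F1 | step 2 | 1,4-dibromo-2-nitrobenzene | O=[N+]([O-])c1cc(Br)ccc1Br
F2 | step 2 | 4,7-dibromo-1H-indole | Brc1ccc(Br)c2[nH]ccc12
F3 | step 4 | tert-butyl 3,4,7-tribromo-1H-indole-1-carboxylate | CC(C)(C)OC(=O)n1cc(Br)c2c(Br)ccc(Br)c12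
F4 | step 4 | tert-butyl 2,3,4,7-tetrabromo-1H-indole-1-carboxylate | CC(C)(C)OC(=O)n1c(Br)c(Br)c2c(Br)ccc(Br)c12
F0 | step 1 | none | none
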